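The data were generated by integration from invented constants; scatter was added.

The slow part of this flask is its tail, where the last first end groups react with little more than the small excess of second end groups.

- violet: first end groups 0.10 M; second end groups 0.11 M; scavenger 0.24 M; run made earlier
- flask: first end groups 0.10 M; second end groups 0.110 M; scavenger 0.120 M; time 10 d

violet run (percent of the first end groups charged)

| time / h | first end groups / % | links / % |
|---|---|---|
| 10.0 | 36.6 | 64.4 |
| 20.0 | 21.5 | 79.7 |
| 30.0 | 14.1 | 86.2 |
| 40.0 | 9.7 | 91.2 |
| 50.0 | 7.8 | 92.1 |

(scatter of a reading: 1 percentage point)

- the analysis behind the earlier runs scatters by 1 percentage point, standard deviation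
- the earlier runs do not show how much of second end groups is bound; that part of a forecast is a guess
- no earlier run changes the charge of scavenger; that part of a forecast is a guess

1. part of the first end groups that has reacted at 10 d
2. share of the unused second end groups that is free and not bound as idle adduct, at 10 d

I began from the end state. First end groups are the limiting reagent, so c(second end groups) heads for the excess, 0.0100 M, and the decay there is pseudo-first-order. For a rate proportional to both concentrations, the ratio c(second end groups)/c(first end groups) grows exponentially. Its time constant is the reciprocal of the rate constant times the excess. The first violet reading gave 2.85 d, the tail time constant, a reading carrying the scatter of 1 percentage point. The violet excess is the same, and I guessed that the scavenger charge does not alter it.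

The flask then runs for 3.51 time constants. For a lower bound on c I reckoned with equal charges, without the excess, and got 97.2%. Putting c(second end groups) equal to the excess in the ratio gave me an upper bound of 99.7%. Writing c(second end groups) exactly as c(first end groups) plus the excess tightened this to 99.7%. The runs gave me nothing to bracket fr.

The forecast said 99.8%, close to my upper bound, and 70% for fr: “Taking K of about 3–4 (a guess), fr is about 70%.”

The flask gave 99.7% and >99.9%, with idle adduct at 8.37 × 10⁻⁸ M.

    links + released group → side product (k = 0.342 L mol⁻¹ h⁻¹)
    first end groups + second end groups ⇌ links + released group (K = 2.04, k = 1.50 L mol⁻¹ h⁻¹)
    crystals ⇌ released group, rate k3*(cs3 - [released group]) while solid is left; crystals form when [released group] > cs3 (solubility = 1.70 mM, k = 17.2 h⁻¹)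
    second end groups + released group ⇌ idle adduct, settled at all times (K = 4.20 L mol⁻¹)
    scavenger + released group → scavenged by-product (k = 104 L mol⁻¹ h⁻¹)

The neighbour flask with 0.066 M of second end groups makes them the limiting reagent, with an excess of first end groups of 0.0340 M. Its tail time constant scales inversely with the excess, to 0.838 d, so 10 d is 11.9 time constants and the end state should stand, with c at 66.0%. That neighbour gave 66.0%, with second end groups at 0% and first end groups at 34.0%.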